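All runs are simulated on assumed constants; the scatter is artificial.

Target reads 0% at the end of the theta run, so follow the feed instead. There, substrate and intermediate A together read 100% at 8.00 h.

| flask | substrate | gas | remark | time |
|---|---|---|---|---|
| eta | 0.050 M (fed, over 8.0 h) | 22 mM (held) | the very flask that is asked about, followed so far |  |
| theta | 0.034 M (fed, over 8.0 h) | 22 mM (held) | run made earlier |  |
| flask | 0.050 M (fed, over 8.0 h) | 22 mM (held) |  | 8.0 h |

eta run (percent of the substrate charged)

| time / min | substrate / % | intermediate A / % | target / % |
|---|---|---|---|
| 6.00 | 1 | 0 | 2 |
| 20.0 | 5 | 1 | 0 |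
| 30.0 | 7 | 2 | 0 |
| 50.0 | 9 | 3 | 0 |
| 80.0 | 15 | 4 | 0 |
| 90.0 | 15 | 7 | 0 |

theta run (percent of the substrate charged)

| time / h | substrate / % | intermediate A / % | target / % |
|---|---|---|---|
| 0.667 | 7 | 1 | 0 |
| 1.00 | 9 | 1 | 0 |
| 2.00 | 17 | 8 | 0 |
| 3.00 | 23 | 16 | 0 |
| 5.00 | 28 | 36 | 1 |
| 8.00 | 32 | 68 | 0 |

(scatter of a reading: 1.5 percentage points)

- which holds at 8.0 h: what has brought the reaction to rest, or that it has not come to rest (forward and back rates have come level / it is still moving / all of the substrate has reacted)
- how much of the substrate has reacted by 8.0 h
- how much intermediate A there is at 8.0 h, in percent of the substrate charged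

- at the start none of reagent is dissolved
- the earlier runs were read with a standard deviation of 1.5 percentage points
- reactions considered so far: substrate <-> intermediate A; substrate <-> intermediate B; intermediate B <-> intermediate C; reagent + intermediate C -> side product A; intermediate B -> side product B; reagent + intermediate C -> target; gas <-> reagent
- what has gone from substrate into another species counts as reacted, even if it can come back
- percentages count the whole charge, also what has not yet gone in
- the reaction counts as stopped when no species that holds the substrate changes by six tenths of a point or more over the second half of the time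

The feed brings in 0.125 h⁻¹ of the charge. If substrate leaves by a first-order loss and has levelled off, loss equals feed, and [substrate] in percent divided by the feed is a time: 2.56 h from the last theta reading.

That link is weak, since the substrate readings of the theta run still climb, by 0.0133 h⁻¹ of the charge between 5.00 h and 8.00 h. So take the loss as feed minus rise, and divide the mean substrate of those readings by it. This gives the holding time, the mean residence time of substrate in the flask: 2.69 h.

Counted in percent of the charge, a first-order loss with a steady feed over the same dosing time does not depend on the charge, so you can test this on the eta flask: at 90.0 min it predicts 14.4% substrate, and the reading is 15%. At 8.0 h my reckoning leaves 31.9% substrate, so 68.1% has reacted, and I take nearly all of it as intermediate A, as the last theta readings show. Intermediate A is then still gaining 0.119 h⁻¹ of the charge, so the flask is moving.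

The forecast stands a little above my reckoning: it says it is still moving, with 69.5% reacted (64% to 75%) and 69% intermediate A (62% to 74%), adding: “There is no sign of the reverse reaction yet.”

At 8.0 h the eta flask gives: it is still moving, with 70.1% reacted and 68.5% intermediate A.

    substrate ⇌ intermediate A (K = 39.0, k = 0.410 h⁻¹)
    substrate ⇌ intermediate B (K = 1.90, k = 0.00990 h⁻¹)
    intermediate B ⇌ intermediate C (K = 9.70, k = 0.0670 h⁻¹)
    reagent + intermediate C → side product A (k = 1.10 L mol⁻¹ h⁻¹)
    intermediate B → side product B (k = 0.0290 h⁻¹)
    reagent + intermediate C → target (k = 2.10 L mol⁻¹ h⁻¹)
    gas ⇌ reagent, rate k7*(csat - [reagent]) (kL = 0.740 h⁻¹)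

In the eta flask, substrate went to intermediate A for as long as the feed ran, the turnover of that step reaching its midpoint at 4.92 h. The path from intermediate B to intermediate C had carried a net 0.293% of the charge by 8.0 h. Read at 20 h, with the feed long over, the holding time would drain the 30% substrate to 0.343%. That flask instead holds 2.55% substrate beside 94.9% intermediate A.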